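**Plan**

1. Retrosynthesis: the two aryl O–Si bonds are cut first. The lactone is then cut at O1–C2 and C4–C4a into enal 3 and stilbene resorcinol 7. Compound 7 is cut at its aryl–vinyl bond (Heck, 5 + 6) and 3 at Cα=Cβ (Wittig on 2).
2. Enabling feature: the ring O1–C2–C3–C4–C4a–C8a is a three-carbon acyl bridge (C2, C3, C4, with the guaiacyl group on C4) between phenol oxygen O1 and its ortho carbon C4a of a 3,5-dihydroxystilbene. C4a is also para to the C7 hydroxyl and has a symmetry twin, so the resorcinol can act as a C,O-bis-nucleophile towards an enoyl electrophile.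
3. Forward: steps 1–2 build the enal arm from vanillin, and steps 3–4 build the stilbene arm from 2-methoxy-4-vinylphenol and 5-bromoresorcinol. Step 5 joins the arms and closes the only ring made in the route (C4–C4a first, O1–C2 second). Step 6 removes the silyl groups.
4. Stereochemistry: C4 (R) is the only stereocentre and is set in step 5 by a chiral aminoindanol-derived triazolylidene. The E-alkenes come from the stabilised ylide (step 2) and from syn-insertion/syn-β-hydride elimination (step 4).
5. Protecting group: triisopropylsilyl (TIPS) on both guaiacol hydroxyls, chosen because it should withstand amine base at 100 °C and the carbene medium and is removed by buffered fluoride.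

Key step: step 5

Assumption: the (5aR,10bS) N-mesityl aminoindanol-derived triazolium chloride (Cc1cc(C)c(-[n+]2cn3c(n2)CO[C@@H]4Cc5ccccc5[C@@H]43)c(C)c1.[Cl-]) is taken to leave open the β-face of enoyl azolium 8 that leads to (4R); this sense of induction has to be confirmed on 10 or 11, and the (5aS,10bR) antipode, equally accessible, would replace it with no other change.

**Route**

Step 1
Reactants: 1 vanillin
Product: 2 3-methoxy-4-(triisopropylsilyloxy)benzaldehyde
Conditions: TIPSCl (1.2 equiv), imidazole (2.5 equiv), DMF, 0 °C to rt
Reagents that add atoms: triisopropylsilyl chloride, CC(C)[Si](Cl)(C(C)C)C(C)C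
Why: Imidazole-promoted O-silylation of a phenol is a standard protection, and the aldehyde is inert to it.

Step 2
Reactants: 2 3-methoxy-4-(triisopropylsilyloxy)benzaldehyde
Product: 3 (E)-3-[3-methoxy-4-(triisopropylsilyloxy)phenyl]prop-2-enal
Conditions: Ph3P=CHCHO (1.1 equiv), toluene, 80 °C
Reagents that add atoms: (triphenylphosphoranylidene)acetaldehyde, O=CC=P(c1ccccc1)(c1ccccc1)c1ccccc1
Why: Wittig olefination with the formyl-stabilised ylide adds the two-carbon enal unit with E-selectivity, only a slight excess of the weakly nucleophilic ylide being used so that the product enal is not homologated a second time, and the aryl silyl ether is inert to these neutral conditions.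

Step 3
Reactants: 4 2-methoxy-4-vinylphenol
Product: 5 (2-methoxy-4-vinylphenoxy)triisopropylsilane
Conditions: TIPSCl (1.2 equiv), imidazole (2.5 equiv), DMF, 0 °C to rt, trace BHT
Reagents that add atoms: triisopropylsilyl chloride, CC(C)[Si](Cl)(C(C)C)C(C)C
Why: The same phenol silylation as in step 1, run at or below room temperature with a radical inhibitor so that the styrene does not polymerise.

Step 4
Reactants: 5 (2-methoxy-4-vinylphenoxy)triisopropylsilane; 6 5-bromoresorcinol
Product: 7 5-[(E)-2-[3-methoxy-4-(triisopropylsilyloxy)phenyl]ethenyl]benzene-1,3-diol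
Conditions: Pd(OAc)2 (5 mol%), P(o-tol)3 (10 mol%), Et3N (3 equiv), DMF, 100 °C, argon
Reagents that add atoms: none
Why: Mizoroki–Heck coupling, in which oxidative addition of the aryl bromide, syn-insertion of the terminal alkene with aryl delivery to the unsubstituted carbon and syn-β-hydride elimination should give the E-stilbene; free bromophenols are tolerated by the P(o-tol)3 catalyst system, and the hindered aryl TIPS ether should withstand triethylamine at this temperature.

Step 5
Reactants: 3 (E)-3-[3-methoxy-4-(triisopropylsilyloxy)phenyl]prop-2-enal; 7 5-[(E)-2-[3-methoxy-4-(triisopropylsilyloxy)phenyl]ethenyl]benzene-1,3-diol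
Product: 10 (4R)-7-hydroxy-4-[3-methoxy-4-(triisopropylsilyloxy)phenyl]-5-[(E)-2-[3-methoxy-4-(triisopropylsilyloxy)phenyl]ethenyl]chroman-2-one, via enoyl triazolium salt 8 (not isolated), via β-arylated acyl triazolium salt 9 (not isolated)
Conditions: 7 (1.3 equiv), 3 (1.0 equiv), (5aR,10bS) N-mesityl aminoindanol triazolium chloride (10 mol%), 3,3',5,5'-tetra-tert-butyldiphenoquinone (1.2 equiv), i-Pr2NEt (20 mol%), 4 Å MS, toluene/THF, 25 °C, argon
Reagents that add atoms: none
Why: The triazolylidene adds to enal 3 and the diphenoquinone oxidises the resulting Breslow intermediate to enoyl triazolium 8, an activated feruloyl equivalent; the resorcinol ring of 7 then bonds through its C2 to the β-carbon (direct conjugate addition, or reversible 1,2-addition of the phenol followed by a Claisen-type [3,3] shift), and tautomerisation of the azolium enol gives acyl triazolium 9. The adjacent phenol oxygen closes the lactone by a 6-exo-trig addition–elimination at the acyl carbon (O1–C2), which frees the carbene for the next turnover. The closest known reaction type is the carbene-catalysed oxidative [3+3] annulation of enals with naphthols and other electron-rich phenols to 4-aryl-3,4-dihydrocoumarins. C4 is created in the C4–C4a bond formation under catalyst control: the indane of the aminoindanol-derived azolium covers one face of the planar enoyl unit, so the arene is delivered to the open face of the β-carbon. The step needs carbon attack next to the styryl group in preference to the carbon between the two hydroxyls, C- over O-acylation and a single annulation; para-hydroxyl activation of two symmetry-equivalent ring carbons favours the first, O-acylation is reversible because aryl enoates re-enter the acyl azolium manifold, and the acyloxy group of 10 together with the excess of 7 holds back a second annulation. The TIPS ethers keep the two para-hydroxystyrene-type phenols, which the quinone would otherwise oxidise to quinone methides, out of play.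

Step 6
Reactants: 10 (4R)-7-hydroxy-4-[3-methoxy-4-(triisopropylsilyloxy)phenyl]-5-[(E)-2-[3-methoxy-4-(triisopropylsilyloxy)phenyl]ethenyl]chroman-2-one
Product: 11 (4R)-7-hydroxy-4-(4-hydroxy-3-methoxyphenyl)-5-[(E)-2-(4-hydroxy-3-methoxyphenyl)ethenyl]chroman-2-one
Conditions: TBAF (2.4 equiv), AcOH (2.4 equiv), THF, 0 °C, argon; mildly acidic work-up
Reagents that add atoms: none
Why: Fluoride cleaves the aryl silyl ethers (strong Si–F bond, phenoxide leaving group) while the acetic acid buffer protonates the phenolates as they form, so that the base-sensitive aryl lactone and the oxidisable 4-hydroxystilbene are not exposed to basic fluoride, and C4, a non-enolisable diarylmethine, should keep its configuration.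

**Compound list**

1 | vanillin (4-hydroxy-3-methoxybenzaldehyde) | COc1cc(C=O)ccc1O | starting material
2 | 3-methoxy-4-(triisopropylsilyloxy)benzaldehyde | COc1cc(C=O)ccc1O[Si](C(C)C)(C(C)C)C(C)C | intermediate
3 | (E)-3-[3-methoxy-4-(triisopropylsilyloxy)phenyl]prop-2-enal (O-TIPS coniferaldehyde) | COc1cc(/C=C/C=O)ccc1O[Si](C(C)C)(C(C)C)C(C)C | intermediate
4 | 2-methoxy-4-vinylphenol | COc1cc(C=C)ccc1O | starting material
5 | (2-methoxy-4-vinylphenoxy)triisopropylsilane | COc1cc(C=C)ccc1O[Si](C(C)C)(C(C)C)C(C)C | intermediate
6 | 5-bromoresorcinol (5-bromobenzene-1,3-diol) | Oc1cc(O)cc(Br)c1 | starting material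
7 | 5-[(E)-2-[3-methoxy-4-(triisopropylsilyloxy)phenyl]ethenyl]benzene-1,3-diol (4'-O-TIPS isorhapontigenin) | COc1cc(/C=C/c2cc(O)cc(O)c2)ccc1O[Si](C(C)C)(C(C)C)C(C)C | intermediate
8 | enoyl triazolium salt: (E)-3-[3-methoxy-4-(triisopropylsilyloxy)phenyl]prop-2-enoyl derivative of the (5aR,10bS) catalyst, drawn as the chloride, formed in the flask | O=C(/C=C/c1ccc(O[Si](C(C)C)(C(C)C)C(C)C)c(OC)c1)c1[n+](-c2c(C)cc(C)cc2C)nc2CO[C@@H]3Cc4ccccc4[C@@H]3n12.[Cl-] | intermediate
9 | β-arylated acyl triazolium salt: (3R)-3-aryl-3-(2,4-dihydroxy-6-styrylphenyl)propanoyl derivative of the catalyst, drawn as the chloride, formed in the flask | O=C(C[C@H](c1ccc(O[Si](C(C)C)(C(C)C)C(C)C)c(OC)c1)c1c(O)cc(O)cc1/C=C/c1ccc(O[Si](C(C)C)(C(C)C)C(C)C)c(OC)c1)c1[n+](-c2c(C)cc(C)cc2C)nc2CO[C@@H]3Cc4ccccc4[C@@H]3n12.[Cl-] | intermediate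
10 | (4R)-7-hydroxy-4-[3-methoxy-4-(triisopropylsilyloxy)phenyl]-5-[(E)-2-[3-methoxy-4-(triisopropylsilyloxy)phenyl]ethenyl]chroman-2-one | COc1cc(/C=C/c2cc(O)cc3c2[C@@H](c2ccc(O[Si](C(C)C)(C(C)C)C(C)C)c(OC)c2)CC(=O)O3)ccc1O[Si](C(C)C)(C(C)C)C(C)C | intermediate
11 | (4R)-7-hydroxy-4-(4-hydroxy-3-methoxyphenyl)-5-[(E)-2-(4-hydroxy-3-methoxyphenyl)ethenyl]chroman-2-one (CNP0277187.1) | COc1cc(/C=C/c2cc(O)cc3c2[C@@H](c2ccc(O)c(OC)c2)CC(=O)O3)ccc1O | target

**Step count**

Total step count: 6. Longest linear sequence: 4 steps (3 → 4 → 5 → 6 from compound 4, or 1 → 2 → 5 → 6 from compound 1).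

**Steps most likely to fail**

Step 5. The β-addition to the electron-rich enoyl azolium may be sluggish, because the para-silyloxy group lowers its electrophilicity. The reaction may also stop at O-acylation, alkylate the carbon between the two hydroxyls, or discriminate poorly between the two faces. The fallback forms the same two bonds in two operations from 3 and 7, using iminium activation in place of the acyl azolium. Compounds 3 and 7 are combined with (R)-α,α-diphenylprolinol trimethylsilyl ether (20 mol%) and benzoic acid in toluene at 0 °C to rt. This Friedel–Crafts alkylation/hemiacetalisation cascade is known for naphthols and activated phenols and should give the (4R)-chroman-2-ol, lactol F1, as an anomeric mixture; the (R)-catalyst is expected to shield the face that would lead to (4S). Oxidation of the lactol F1 with Ag2CO3 on Celite in toluene at reflux, which should leave the resorcinol-type phenol and the stilbene untouched, returns to the route at 10.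

Step 4. Phenoxide coordination may deactivate the palladium catalyst, the silyl group of 5 may transfer to the resorcinol oxygens at 100 °C, or the electron-rich styrene may be arylated at its internal carbon. The fallback masks the hydroxyls. Compound 6 is acetylated (Ac2O, pyridine) to 5-bromo-1,3-phenylene diacetate F2. Heck coupling of F2 with 5 (Pd(OAc)2, P(o-tol)3, Et3N, DMF) should give the stilbene diacetate F3. Brief ammonolysis of F3 (NH3 in MeOH, 0 °C), which cleaves aryl acetates much faster than the hindered aryl silyl ether, returns to the route at 7.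

Step 6. Fluoride or a liberated phenolate may open the activated aryl lactone, which would lead to intermolecular transesterification, and the freed 4-hydroxystilbene phenolate may be oxidised by air. The fallback opens the lactone on purpose instead of trying to preserve it. Compound 10 is treated under argon with excess unbuffered TBAF in wet THF and then with aqueous LiOH in the same flask. This removes both silyl groups and saponifies the lactone, and acidification to pH 3 gives the seco acid F4, (3R)-3-[2,4-dihydroxy-6-[(E)-2-(4-hydroxy-3-methoxyphenyl)ethenyl]phenyl]-3-(4-hydroxy-3-methoxyphenyl)propanoic acid. The seco acid F4, an ortho-hydroxy dihydrocinnamic acid with a single ortho hydroxyl, should relactonise on warming in acetic acid at 50 °C, returning to the route at 11 with C4 unchanged.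

**Further compounds**

F1 | step 5 | (4R)-4-[3-methoxy-4-(triisopropylsilyloxy)phenyl]-5-[(E)-2-[3-methoxy-4-(triisopropylsilyloxy)phenyl]ethenyl]chromane-2,7-diol (lactol, anomeric mixture) | COc1cc(/C=C/c2cc(O)cc3c2[C@@H](c2ccc(O[Si](C(C)C)(C(C)C)C(C)C)c(OC)c2)CC(O)O3)ccc1O[Si](C(C)C)(C(C)C)C(C)C
F2 | step 4 | 5-bromo-1,3-phenylene diacetate | CC(=O)Oc1cc(Br)cc(OC(C)=O)c1
F3 | step 4 | 5-[(E)-2-[3-methoxy-4-(triisopropylsilyloxy)phenyl]ethenyl]-1,3-phenylene diacetate | COc1cc(/C=C/c2cc(OC(C)=O)cc(OC(C)=O)c2)ccc1O[Si](C(C)C)(C(C)C)C(C)C
F4 | step 6 | (3R)-3-[2,4-dihydroxy-6-[(E)-2-(4-hydroxy-3-methoxyphenyl)ethenyl]phenyl]-3-(4-hydroxy-3-methoxyphenyl)propanoic acid | COc1cc(/C=C/c2cc(O)cc(O)c2[C@@H](c2ccc(O)c(OC)c2)CC(=O)O)ccc1O
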